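**Remarks on the chemistry (assumptions)**

- The boron diol and the phenol protecting groups are treated as spectator groups. β-Substituted alkenyl pinacol boronates tend to hand the alkenyl group directly to palladium, so the styrenyl boron unit is used as its ester with cis-1,2-dimethylacenaphthene-1,2-diol ("mac" ester). The aryllithium of the key step carries two identical silyl ethers, so that the later ring closure meets only one kind of ortho carbon. Bonds formed and carbon skeletons of precursor 9 and product 16 are those of the key disconnection.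
- Check of structures: the (1S,2R) configuration of 16 maps onto Cb (S) and Ca (R) of 47 after retentive C–B oxidation, and anti addition to the E-alkene gives the trans aryl/hydroxyl pair. No structural correction was needed.
- The sense of induction of the ferrocenyl bisphosphine on these ate complexes is assumed. All three couplings (steps 8, 18, 24) need the same alkene face, so one antipode serves throughout; the (Sp,Sp) antipode replaces the (Rp,Rp) one if a pilot run shows the opposite sense.
- 4-Methoxyphenyllithium 29 is needed in two couplings. It is made once (step 17) as a titrated ethereal solution and drawn on in steps 18 and 24; it is assumed to keep its titre at −20 °C under argon over the few days between the two.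
- Compounds 10 and 21 are taken as catalogue compounds.

## Structural features

The target is a resveratrol tetramer with eight benzene rings, three trans-2,3-diaryl-2,3-dihydrobenzofurans (rings A, B, C) and one cycloheptane. The cycloheptane is fused to the benzo ring of ring A (arene E) and to a 3,5-dioxygenated benzene (arene D), and it contains C3 of ring A (C3A). The units form a chain: C2A carries C5 of the benzo ring of ring B, C3B carries C4 of the benzo ring of ring C, C3C carries a 3,5-dihydroxyphenyl group, and C2B and C2C each carry a 4-hydroxyphenyl group. The eight stereocentres fall into four vicinal trans pairs, Cb(OH)–Ca(4-hydroxyphenyl) in the cycloheptane (S, R), C3A–C2A (R, R), C3B–C2B (R, R) and C3C–C2C (R, R), and Ca and C3A are attached to neighbouring carbons of arene D with H at C3A cis to the aryl group at Ca. Fragile groups are the nine phenols (oxidation), the three benzylic C2–O bonds next to para-oxygenated aryl groups (acid opens them, and the cation at C2B lies within reach of the resorcinol ring on C3C), and the benzylic alcohol at Cb. The real difficulty is that the four stereo pairs are insulated from one another by arenes, so each needs its own source of absolute configuration, and that arene D and the benzo ring of ring C are crowded 1,2,3,5-tetrasubstituted benzenes. The key step exploits the Ca–Cb pair: two adjacent sp3 carbons that carry arene D and 4-hydroxyphenyl (Ca) and arene E and oxygen (Cb). The same Ar–CH(O)–CH(Ar)(Ar) pattern reappears at C2B–C3B and C2C–C3C once the ring O–C2 bonds are cut.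

## Logic of the disconnections

**47 to 46.** The nine O–C bonds of the protecting groups are cut (eight O–CH3 and the O–CH2OCH3 at Cb). Nine free phenols cannot pass through organolithium, palladium and oxidation chemistry. Nothing is gained in skeleton. The forward step needs a Lewis acid that cleaves aryl methyl ethers without opening the three benzylic C2–O bonds or ionising the Cb–O bond.

**46 to 45.** The C3A–arene E bond and the O–C2A bond are cut. Both belong to one alkene and to the ortho carbon and oxygen of one phenol, so ring A and the cycloheptane fall away together and C3A and C2A return to an E-alkene. This removes two rings and two stereocentres. The forward step must join the alkene carbon remote from the ring B aryl group to the arene, must meet only one kind of ortho carbon (hence two free hydroxyl groups in 45), and must take its facial selectivity from Ca and Cb.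

**45 to 20 and 43 (through 44).** The bond between the alkene and C5 of the benzo ring of ring B is cut. This splits the molecule into two halves of similar size, each with four of the eight stereocentres, and the E geometry is carried in by 20. The forward step must activate an electron-rich aryl chloride and free the two phenols without acid.

**20 back to 16 (through 19, 18, 17).** These are changes of functional groups only: one-carbon extension of an aldehyde, acetal to aldehyde, O-protection at Cb, and C–B to C–O. The order is forced: a free Cb–OH beside a free aldehyde would close to a six-membered lactol, and free phenols on arene E would add to the aldehyde. The demand is retention at Cb in the oxidation.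

**16 to 9, 11 and 13 (through 15 and 14).** The Cb–arene E bond and the Ca–(4-methoxyphenyl) bond are cut. The Ca–Cb unit is then seen as an alkene that is arylated on both carbons from opposite faces. Three simple arenes result, and both stereocentres come from one catalyst. The forward step must let the 1,2-shift win over direct transfer of the alkenyl group to palladium, and must use one alkene face.

**9, 11, 13 to starting materials.** 9 goes back to 7 and 2 (B–C bond by hydroboration, diol exchange), 7 to 4 and then 3 (aryl–alkyne bond, C–Br bond), 2 to 1 (two C–CH3 bonds), 11 to 10 and 13 to 12 (O–Si and O–S bonds). The demand is regiocontrol in the bromination of 3 and E geometry in the hydroboration.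

**43 to 42, then to 39, 29 and 34 (through 41 and 40).** The O–C2B bond is cut first: a para-methoxybenzylic carbinol next to a phenol closes to the trans ring, so C2B needs no control of its own. Then the C3B–C4(ring C) bond and the C2B–anisyl bond are cut in the same way as in 16. This removes ring B and two stereocentres and leaves a chloride as the handle. The forward coupling must accept a hindered triflate, override the existing stereocentres by catalyst control and leave the chloride alone.

**34 to 33 and 32, then to 25, 29 and 27 (through 31 and 30).** The O–S bond, the O–C2C bond and then the C3C–(3,5-dimethoxyphenyl) and C2C–anisyl bonds are cut. The central arene of 32 has two equivalent ortho oxygens. Whichever closes the ring, the other is left at C4, exactly where ring B must be attached. The demand is the same as for 16.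

**25, 39, 27 and 29 to starting materials.** 25 goes back to 23 and 2 and on to 22 and 21; 39 to 37 and 2 and on to 36 and 35; 27 to 26; 29 to 28. The cuts are B–C, alkyne C–C, O–CH2, O–S and C–Li bonds; the forward steps are standard, and the only demand is that one batch of 29 serves both couplings.

## Other disconnections considered

Alternative 1: The cut runs through the benzo ring of ring C, which is built de novo by a Danheiser benzannulation. In the forward step, cyclobutenone A2 (C3B on its β-carbon, the 3,5-dimethoxybenzyl group on C4) is heated with siloxyalkyne A3. A sequence of 4π opening, (2+2) addition, 4π opening and 6π closure would give phenol A1 with the free hydroxyl next to the benzyl carbon and the silyl ether meta to it.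
- In its favour: the substitution pattern of the crowded arene is dictated by the pericyclic sequence, and the two oxygens emerge already differentiated. No metal is involved. The aryl bromide survives and is a more reactive later handle than the chloride of 43; on these three points the alternative is the better plan.
- Against it: C3B sits on a carbon vinylogous to the cyclobutenone carbonyl and could epimerise during heating. After the benzannulation C3C and C2C are still missing, and they would have to be made from a benzylic CH2 with induction only from the distant ring B centres. The chosen plan sets C3C by a catalyst (step 18).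
- Comparison: the alternative is strong on arene construction and weak on stereocontrol, and it leaves the cycloheptane untouched. The making of A2 should cost at least as many steps as the route to 34.

Alternative 2: The cut is the Ca–Cb bond. In the forward step, aldehyde A5 (formyl group on arene E, para-quinone methide on the carbon attached to arene D) meets a triazolium-derived carbene. The acyl anion equivalent adds 1,6 to the quinone methide, closing the cycloheptane as ketone A4, which is reduced afterwards.
- In its favour: rings A, B and C are in place before the seven-membered ring closes. Ca is then α to a ketone and can be corrected by equilibration; this answers the weakest point of the chosen plan (facial selectivity in step 27), and here the alternative is the better one. No oxidant is used in the presence of electron-rich rings, which is also better.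
- Against it: a para-quinone methide without flanking alkyl groups is short-lived and can be attacked by the carbene itself. The aldehyde is hindered. The absolute configuration must come from a separate asymmetric construction of ring A. The reduction must deliver the trans alcohol.
- Comparison: the chosen plan sets Ca and Cb in an open chain by catalyst control, while the alternative relies on substrate control in a ring. Step economy should be about equal.

Alternative 3: The cut takes both O–C2 bonds of rings B and C at once. In the forward step, diol diphenol A7 in CF3CO2H would ionise at both carbinols, and each cation would be captured by the neighbouring phenol to give bromide A6.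
- In its favour: one operation closes two rings, and the carbinol centres need no control. On mechanism this is the equal of steps 19 and 25, which use the same closure one ring at a time. It is one step shorter, and the bromide is a more reactive handle than the chloride of 43 (better).
- Against it: A7 must already hold C3B and C3C in the right configuration on neighbouring positions of one arene, and the disconnection does not say how. Two cations at once raise the chance that the one at C2B is captured by the dimethoxyphenyl ring (seven-membered ring) or loses the doubly benzylic proton.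
- Comparison: the chosen plan supplies both diarylmethine centres by catalyst and exposes one cation at a time. The bromide could not pass through the palladium steps used here.

Key step: step 8

## Route

Step 1
Reactants: 1 acenaphthylene-1,2-dione
Product: 2 cis-1,2-dimethyl-1,2-dihydroacenaphthylene-1,2-diol (mac diol)
Conditions: MeMgBr (3 equiv), THF, 0 °C to rt; recrystallisation
Reagents that add atoms: methylmagnesium bromide, C[Mg]Br
Why: Twofold 1,2-addition to the diketone; the second methyl group should enter anti to the magnesium alkoxide and give the cis (meso) diol needed for a cyclic boronic ester, and recrystallisation removes any trans isomer.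

Step 2
Reactants: 3 3,5-dimethoxybenzaldehyde
Product: 4 2-bromo-3,5-dimethoxybenzaldehyde
Conditions: NBS, MeCN, rt
Reagents that add atoms: N-bromosuccinimide, O=C1CCC(=O)N1Br
Why: Electrophilic aromatic bromination; C2 is para to one methoxy group and ortho to the other, and the position between the two methoxy groups is more hindered.

Step 3
Reactants: 4 2-bromo-3,5-dimethoxybenzaldehyde
Product: 5 3,5-dimethoxy-2-[(trimethylsilyl)ethynyl]benzaldehyde
Conditions: ethynyltrimethylsilane, Pd(PPh3)2Cl2 (3 mol %), CuI (5 mol %), Et3N, THF, 60 °C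
Reagents that add atoms: ethynyltrimethylsilane, C#C[Si](C)(C)C
Why: Sonogashira coupling; the ortho formyl group activates the electron-rich aryl bromide toward oxidative addition.

Step 4
Reactants: 5 3,5-dimethoxy-2-[(trimethylsilyl)ethynyl]benzaldehyde
Product: 7 1-(dimethoxymethyl)-2-ethynyl-3,5-dimethoxybenzene, via silylalkyne dimethyl acetal 6 (not isolated)
Conditions: HC(OMe)3, TsOH·H2O (cat.), MeOH, rt; then K2CO3 (excess), rt
Reagents that add atoms: trimethyl orthoformate, COC(OC)OC; methanol, CO
Why: Acid-catalysed acetalisation masks the aldehyde before base is added, and methanolysis of the C–Si bond then frees the terminal alkyne in the same flask.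

Step 5
Reactants: 7 1-(dimethoxymethyl)-2-ethynyl-3,5-dimethoxybenzene; 2 mac diol
Product: 9 (E)-2-[2-(dimethoxymethyl)-4,6-dimethoxyphenyl]ethenylboronic acid mac ester, via E-alkenyl catechol boronate 8 (not isolated)
Conditions: catecholborane, dicyclohexylborane (10 mol %), THF, rt; then 2, rt; Et3N-deactivated silica
Reagents that add atoms: catecholborane, B1Oc2ccccc2O1
Why: Syn hydroboration of the terminal alkyne puts boron on the terminal carbon and gives the E-alkenyl catechol ester, which exchanges readily with the tertiary cis-diol 2.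

Step 6
Reactants: 10 5-bromobenzene-1,3-diol
Product: 11 1-bromo-3,5-bis(triisopropylsilyloxy)benzene
Conditions: TIPSCl, imidazole, DMF, rt
Reagents that add atoms: chlorotriisopropylsilane, CC(C)[Si](Cl)(C(C)C)C(C)C
Why: Silylation of both phenols; aryl triisopropylsilyl ethers survive t-BuLi at −78 °C, mild base and mild acid, and fall to fluoride.

Step 7
Reactants: 12 4-methoxyphenol
Product: 13 4-methoxyphenyl trifluoromethanesulfonate
Conditions: Tf2O, pyridine, CH2Cl2, 0 °C
Reagents that add atoms: trifluoromethanesulfonic anhydride, O=S(=O)(OS(=O)(=O)C(F)(F)F)C(F)(F)F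
Why: O-Sulfonylation of the phenol gives the halide-free aryl electrophile that the coupling needs.

Step 8
Reactants: 11 1-bromo-3,5-bis(triisopropylsilyloxy)benzene; 9 E-alkenylboronic acid mac ester; 13 4-methoxyphenyl trifluoromethanesulfonate
Product: 16 (1S,2R)-1-[3,5-bis(triisopropylsilyloxy)phenyl]-2-[2-(dimethoxymethyl)-4,6-dimethoxyphenyl]-2-(4-methoxyphenyl)ethylboronic acid mac ester, via 3,5-bis(triisopropylsilyloxy)phenyllithium 14 (not isolated), via lithium alkenyl(aryl)borate complex 15 (not isolated)
Conditions: 11, t-BuLi (2 equiv), Et2O, −78 °C; 9, THF, −78 °C to rt; then Pd(OAc)2 (3 mol %), (Rp,Rp)-1,1′-bis[bis(4-methoxy-3,5-dimethylphenyl)phosphino]-2,2′-bis[(S)-α-(dimethylamino)benzyl]ferrocene (MandyPhos type, 3.6 mol %), 13, NaOTf, THF, 60 °C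
Reagents that add atoms: none
Why: Aryllithium 14 adds to boron of 9 to give ate complex 15. Oxidative addition of 13 to zerovalent palladium gives a cationic arylpalladium species that binds the alkene of 15; this triggers 1,2-migration of the aryl group from boron to the α-carbon anti to palladium, and reductive elimination then joins the 4-methoxyphenyl group to the β-carbon. The closest known reaction type is the enantioselective palladium-catalysed conjunctive cross-coupling of β-substituted alkenylboron ate complexes with aryl triflates. No ring is closed. The diarylmethine centre (Ca) is set by the ligand, which decides the alkene face that palladium binds. The boron-bearing centre (Cb) follows from stereospecific anti addition across the E-alkene, which locks the pair in the relative configuration that becomes trans aryl/hydroxyl. The step needs the 1,2-shift to win over direct transfer of the alkenyl group to palladium: the hindered mac diol shields the B–O oxygens through which that transfer runs, and NaOTf removes bromide, which would block the site for alkene binding. The two ortho substituents of the β-aryl group twist it out of the alkene plane and slow alkene binding; this is the main uncertainty.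

Step 9
Reactants: 16 boronic acid mac ester
Product: 17 (1S,2R)-1-[3,5-bis(triisopropylsilyloxy)phenyl]-2-[2-(dimethoxymethyl)-4,6-dimethoxyphenyl]-2-(4-methoxyphenyl)ethan-1-ol
Conditions: NaBO3·4H2O, THF/H2O, rt
Reagents that add atoms: sodium perborate (hydrate water omitted), [Na+].[Na+].O[B-]1(O)OO[B-](O)(O)OO1
Why: Boronate oxidation; the carbon migrates from boron to oxygen with retention, and perborate is mild enough to spare the aryl silyl ethers and the acetal.

Step 10
Reactants: 17 secondary alcohol
Product: 18 1-[(1S,2R)-2-[2-(dimethoxymethyl)-4,6-dimethoxyphenyl]-1-(methoxymethoxy)-2-(4-methoxyphenyl)ethyl]-3,5-bis(triisopropylsilyloxy)benzene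
Conditions: MOMCl, iPr2NEt, n-Bu4NI (cat.), CH2Cl2, 40 °C
Reagents that add atoms: chloromethyl methyl ether, COCCl
Why: O-Alkylation of the hindered alcohol; a free Cb–OH would form a six-membered lactol with the aldehyde of step 11 and would compete for the cation in step 27.

Step 11
Reactants: 18 methoxymethyl ether
Product: 19 2-[(1R,2S)-2-[3,5-bis(triisopropylsilyloxy)phenyl]-2-(methoxymethoxy)-1-(4-methoxyphenyl)ethyl]-3,5-dimethoxybenzaldehyde
Conditions: pyridinium p-toluenesulfonate (cat.), acetone/H2O, rt
Reagents that add atoms: water, O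
Why: Mild hydrolysis of the electron-rich benzaldehyde acetal; aryl silyl ethers and the alkyl MOM ether are stable under these conditions.

Step 12
Reactants: 19 aldehyde
Product: 20 2-[(E)-2-{2-[(1R,2S)-2-[3,5-bis(triisopropylsilyloxy)phenyl]-2-(methoxymethoxy)-1-(4-methoxyphenyl)ethyl]-3,5-dimethoxyphenyl}ethenyl]-4,4,5,5-tetramethyl-1,3,2-dioxaborolane
Conditions: CH2(Bpin)2, lithium 2,2,6,6-tetramethylpiperidide (LiTMP), THF, 0 °C; then 19, −78 °C to rt
Reagents that add atoms: bis(4,4,5,5-tetramethyl-1,3,2-dioxaborolan-2-yl)methane, CC1(C)OB(CB2OC(C)(C)C(C)(C)O2)OC1(C)C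
Why: Boron-Wittig olefination; the lithiated geminal bis(boronate) adds to the aldehyde, and syn elimination of the B–O unit gives the E-alkenyl pinacol boronate.

Step 13
Reactants: 21 2,6-dihydroxy-4-methoxybenzaldehyde
Product: 22 4-methoxy-2,6-bis(methoxymethoxy)benzaldehyde
Conditions: MOMCl, iPr2NEt, CH2Cl2, 0 to 40 °C
Reagents that add atoms: chloromethyl methyl ether, COCCl
Why: O-Alkylation of both hydrogen-bonded phenols; the two identical acetal groups keep the arene symmetric for step 19.

Step 14
Reactants: 22 4-methoxy-2,6-bis(methoxymethoxy)benzaldehyde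
Product: 23 2-ethynyl-5-methoxy-1,3-bis(methoxymethoxy)benzene
Conditions: dimethyl (1-diazo-2-oxopropyl)phosphonate, K2CO3, MeOH, rt
Reagents that add atoms: dimethyl (1-diazo-2-oxopropyl)phosphonate, COP(=O)(OC)C(=[N+]=[N-])C(C)=O
Why: Ohira–Bestmann homologation; the diazomethylphosphonate anion adds to the aldehyde, and loss of phosphate and N2 gives the terminal alkyne under base that MOM ethers tolerate.

Step 15
Reactants: 23 terminal alkyne; 2 mac diol
Product: 25 (E)-2-[4-methoxy-2,6-bis(methoxymethoxy)phenyl]ethenylboronic acid mac ester, via E-alkenyl catechol boronate 24 (not isolated)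
Conditions: catecholborane, dicyclohexylborane (10 mol %), THF, rt; then 2, rt
Reagents that add atoms: catecholborane, B1Oc2ccccc2O1
Why: Syn hydroboration and diol exchange as in step 5.

Step 16
Reactants: 26 3,5-dimethoxyphenol
Product: 27 3,5-dimethoxyphenyl trifluoromethanesulfonate
Conditions: Tf2O, pyridine, CH2Cl2, 0 °C
Reagents that add atoms: trifluoromethanesulfonic anhydride, O=S(=O)(OS(=O)(=O)C(F)(F)F)C(F)(F)F
Why: O-Sulfonylation of the phenol.

Step 17
Reactants: 28 1-bromo-4-methoxybenzene
Product: 29 4-methoxyphenyllithium (titrated solution in Et2O/pentane that also holds the LiBr formed)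
Conditions: t-BuLi (2.0 equiv), Et2O, −78 °C; to 0 °C; titration; kept under argon at −20 °C
Reagents that add atoms: tert-butyllithium, CC(C)(C)[Li]
Why: Bromine–lithium exchange; the second equivalent of t-BuLi destroys the tert-butyl bromide formed, so no alkylating agent is left in the solution. Aryllithiums attack diethyl ether only slowly, so one titrated batch should keep cold for the time between steps 18 and 24, which both draw on it.

Step 18
Reactants: 29 4-methoxyphenyllithium; 25 E-alkenylboronic acid mac ester; 27 3,5-dimethoxyphenyl trifluoromethanesulfonate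
Product: 32 (1S,2R)-2-(3,5-dimethoxyphenyl)-2-[4-methoxy-2,6-bis(methoxymethoxy)phenyl]-1-(4-methoxyphenyl)ethan-1-ol, via lithium alkenyl(aryl)borate complex 30 (not isolated), via boronic acid mac ester 31 (not isolated)
Conditions: 29 (Et2O solution from step 17, 1.0 equiv), 25, THF, −78 °C to rt; Pd(OAc)2 (3 mol %), the ferrocenyl bisphosphine of step 8 (3.6 mol %), 27, NaOTf, THF, 60 °C; then aq NaOH, 30% H2O2, 0 °C to rt
Reagents that add atoms: hydrogen peroxide, OO
Why: Conjunctive cross-coupling as in step 8, followed by retentive oxidation in the same flask; NaOTf removes the bromide that comes in with 29. The unhindered 3,5-dimethoxyphenyl group is delivered from palladium to the β-carbon on the same alkene face as in step 8, which sets the centre that becomes C3C; the carbinol centre follows from anti addition.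

Step 19
Reactants: 32 carbinol
Product: 33 (2R,3R)-3-(3,5-dimethoxyphenyl)-6-methoxy-2-(4-methoxyphenyl)-2,3-dihydro-1-benzofuran-4-ol
Conditions: HCl (conc., 5 equiv), MeOH, 50 °C
Reagents that add atoms: none
Why: Acid removes both MOM groups (methanol traps the methoxymethyl cation) and ionises the para-methoxybenzylic carbinol. Either of the two equivalent ortho phenols closes the five-membered ring; the trans isomer is favoured and C2–O ionisation is reversible, while C3 is untouched.

Step 20
Reactants: 33 phenol
Product: 34 (2R,3R)-3-(3,5-dimethoxyphenyl)-6-methoxy-2-(4-methoxyphenyl)-2,3-dihydro-1-benzofuran-4-yl trifluoromethanesulfonate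
Conditions: Tf2O, pyridine, CH2Cl2, 0 °C
Reagents that add atoms: trifluoromethanesulfonic anhydride, O=S(=O)(OS(=O)(=O)C(F)(F)F)C(F)(F)F
Why: O-Sulfonylation of the remaining phenol, which sits at C4 where ring B has to be attached.

Step 21
Reactants: 35 5-chloro-2-hydroxybenzaldehyde
Product: 36 5-chloro-2-(methoxymethoxy)benzaldehyde
Conditions: MOMCl, iPr2NEt, CH2Cl2, rt
Reagents that add atoms: chloromethyl methyl ether, COCCl
Why: O-Alkylation of the phenol.

Step 22
Reactants: 36 5-chloro-2-(methoxymethoxy)benzaldehyde
Product: 37 4-chloro-2-ethynyl-1-(methoxymethoxy)benzene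
Conditions: dimethyl (1-diazo-2-oxopropyl)phosphonate, K2CO3, MeOH, rt
Reagents that add atoms: dimethyl (1-diazo-2-oxopropyl)phosphonate, COP(=O)(OC)C(=[N+]=[N-])C(C)=O
Why: Ohira–Bestmann homologation as in step 14.

Step 23
Reactants: 37 terminal alkyne; 2 mac diol
Product: 39 (E)-2-[5-chloro-2-(methoxymethoxy)phenyl]ethenylboronic acid mac ester, via E-alkenyl catechol boronate 38 (not isolated)
Conditions: catecholborane, dicyclohexylborane (10 mol %), THF, rt; then 2, rt
Reagents that add atoms: catecholborane, B1Oc2ccccc2O1
Why: Syn hydroboration and diol exchange as in step 5; the aryl chloride is inert.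

Step 24
Reactants: 29 4-methoxyphenyllithium; 39 E-alkenylboronic acid mac ester; 34 ring C triflate
Product: 42 (1S,2R)-2-[5-chloro-2-(methoxymethoxy)phenyl]-2-[(2R,3R)-3-(3,5-dimethoxyphenyl)-6-methoxy-2-(4-methoxyphenyl)-2,3-dihydro-1-benzofuran-4-yl]-1-(4-methoxyphenyl)ethan-1-ol, via lithium alkenyl(aryl)borate complex 40 (not isolated), via boronic acid mac ester 41 (not isolated)
Conditions: 29 (Et2O solution from step 17, 1.0 equiv), 39, THF, −78 °C to rt; Pd(OAc)2 (5 mol %), the ferrocenyl bisphosphine of step 8 (6 mol %), 34, NaOTf, THF, 60 °C; then aq NaOH, 30% H2O2, 0 °C to rt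
Reagents that add atoms: hydrogen peroxide, OO
Why: Conjunctive cross-coupling and retentive oxidation as in step 18. The ligand should override the two remote stereocentres of 34 and set the centre that becomes C3B. The aryl chloride is expected to be inert to the ate complex and to this palladium catalyst at 60 °C.

Step 25
Reactants: 42 carbinol
Product: 43 (2R,3R)-5-chloro-3-[(2R,3R)-3-(3,5-dimethoxyphenyl)-6-methoxy-2-(4-methoxyphenyl)-2,3-dihydro-1-benzofuran-4-yl]-2-(4-methoxyphenyl)-2,3-dihydro-1-benzofuran
Conditions: HCl (conc., 5 equiv), MeOH, 50 °C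
Reagents that add atoms: none
Why: MOM removal and ionisation of the para-methoxybenzylic carbinol as in step 19. Closure by the adjacent phenol oxygen should outrun Friedel–Crafts capture by the dimethoxyphenyl ring and gives the trans ring B with C3B untouched.

Step 26
Reactants: 20 E-alkenyl pinacol boronate; 43 aryl chloride
Product: 45 5-[(1S,2R)-2-{2-[(E)-2-(ring B/C unit of 43 bonded at C5 of ring B)ethenyl]-4,6-dimethoxyphenyl}-1-(methoxymethoxy)-2-(4-methoxyphenyl)ethyl]benzene-1,3-diol, via bis(triisopropylsilyl) ether 44 (not isolated)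
Conditions: Pd(OAc)2 (5 mol %), 2-dicyclohexylphosphino-2′,4′,6′-triisopropylbiphenyl (XPhos, 10 mol %), K3PO4, THF/H2O, 60 °C; then TBAF, THF, 0 °C
Reagents that add atoms: none
Why: Suzuki–Miyaura coupling with retention of the E geometry; the bulky biarylphosphine activates the electron-rich aryl chloride. Fluoride then cleaves only the two aryl O–Si bonds, so the resorcinol is freed without acid.

Step 27
Reactants: 45 E-stilbene resorcinol
Product: 46 Cb-O-methoxymethyl octa-O-methyl ether of 47 with the arene E phenol free (Ca R; Cb S; C3A R; C2A R; C3B R; C2B R; C3C R; C2C R)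
Conditions: Ru(bpz)3(PF6)2 (2 mol %, bpz = 2,2′-bipyrazine), (NH4)2S2O8 (2 equiv), MeCN, blue LEDs, rt
Reagents that add atoms: none
Why: Proposed new method: the excited ruthenium photocatalyst should oxidise the 4-alkoxystilbene of 45 to its radical cation; the resorcinol ring attacks the alkene carbon remote from the ring B aryl group through one of its two equivalent ortho carbons (seven-membered ring), and after rearomatisation and a second one-electron oxidation the para-alkoxybenzylic cation at C2A is captured by the adjacent phenol oxygen to give trans ring A; the closest known reaction types are the visible-light oxidative (3+2) cycloaddition of phenols with electron-rich alkenes and the oxidative coupling of hydroxystilbenes to dihydrobenzofurans. C3A is set by substrate control: the aryl group on Ca, held out of the plane of arene D by the neighbouring methoxy group, should send the styryl arm to the opposite face, which places H at C3A cis to that aryl group as in the target, and C2A then closes trans to C3A.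

Step 28
Reactants: 46 protected tetramer
Product: 47 target tetramer CNP0132116.1
Conditions: BBr3 (excess), CH2Cl2, −78 to 0 °C; aqueous work-up
Reagents that add atoms: none
Why: Lewis acid cleavage of the eight aryl methyl ethers and of the MOM ether at its acetal carbon, so the Cb–O bond is not broken. The benzylic cation at Cb would be meta to both oxygens of arene E and is therefore not readily formed.

## Compound list

1 | acenaphthylene-1,2-dione | O=C1C(=O)c2cccc3cccc1c23 | starting material
2 | cis-1,2-dimethyl-1,2-dihydroacenaphthylene-1,2-diol (mac diol, meso) | O[C@]1(C)c2cccc3cccc(c23)[C@]1(C)O | intermediate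
3 | 3,5-dimethoxybenzaldehyde | COc1cc(C=O)cc(OC)c1 | starting material
4 | 2-bromo-3,5-dimethoxybenzaldehyde | COc1cc(OC)c(Br)c(C=O)c1 | intermediate
5 | 3,5-dimethoxy-2-[(trimethylsilyl)ethynyl]benzaldehyde | COc1cc(OC)c(C#C[Si](C)(C)C)c(C=O)c1 | intermediate
6 | {[2-(dimethoxymethyl)-4,6-dimethoxyphenyl]ethynyl}trimethylsilane | COc1cc(OC)c(C#C[Si](C)(C)C)c(C(OC)OC)c1 | intermediate
7 | 1-(dimethoxymethyl)-2-ethynyl-3,5-dimethoxybenzene | COc1cc(OC)c(C#C)c(C(OC)OC)c1 | intermediate
8 | 2-{(E)-2-[2-(dimethoxymethyl)-4,6-dimethoxyphenyl]ethenyl}-1,3,2-benzodioxaborole | COc1cc(OC)c(/C=C/B2Oc3ccccc3O2)c(C(OC)OC)c1 | intermediate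
9 | (E)-2-[2-(dimethoxymethyl)-4,6-dimethoxyphenyl]ethenylboronic acid, cyclic ester with diol 2 (mac ester) | COc1cc(OC)c(/C=C/B2O[C@]3(C)c4cccc5cccc(c45)[C@]3(C)O2)c(C(OC)OC)c1 | intermediate
10 | 5-bromobenzene-1,3-diol | Oc1cc(O)cc(Br)c1 | starting material
11 | 1-bromo-3,5-bis(triisopropylsilyloxy)benzene | CC(C)[Si](Oc1cc(Br)cc(O[Si](C(C)C)(C(C)C)C(C)C)c1)(C(C)C)C(C)C | intermediate
12 | 4-methoxyphenol | COc1ccc(O)cc1 | starting material
13 | 4-methoxyphenyl trifluoromethanesulfonate | COc1ccc(OS(=O)(=O)C(F)(F)F)cc1 | intermediate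
14 | 3,5-bis(triisopropylsilyloxy)phenyllithium | [Li]c1cc(O[Si](C(C)C)(C(C)C)C(C)C)cc(O[Si](C(C)C)(C(C)C)C(C)C)c1 | intermediate
15 | lithium borate (ate) complex from 9 and 14 | [Li+].COc1cc(OC)c(/C=C/[B-]2(c3cc(O[Si](C(C)C)(C(C)C)C(C)C)cc(O[Si](C(C)C)(C(C)C)C(C)C)c3)O[C@]3(C)c4cccc5cccc(c45)[C@]3(C)O2)c(C(OC)OC)c1 | intermediate
16 | (1S,2R)-1-[3,5-bis(triisopropylsilyloxy)phenyl]-2-[2-(dimethoxymethyl)-4,6-dimethoxyphenyl]-2-(4-methoxyphenyl)ethylboronic acid mac ester | COc1ccc([C@H](c2c(OC)cc(OC)cc2C(OC)OC)[C@H](B2O[C@]3(C)c4cccc5cccc(c45)[C@]3(C)O2)c2cc(O[Si](C(C)C)(C(C)C)C(C)C)cc(O[Si](C(C)C)(C(C)C)C(C)C)c2)cc1 | intermediate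
17 | (1S,2R)-1-[3,5-bis(triisopropylsilyloxy)phenyl]-2-[2-(dimethoxymethyl)-4,6-dimethoxyphenyl]-2-(4-methoxyphenyl)ethan-1-ol | COc1ccc([C@H](c2c(OC)cc(OC)cc2C(OC)OC)[C@H](O)c2cc(O[Si](C(C)C)(C(C)C)C(C)C)cc(O[Si](C(C)C)(C(C)C)C(C)C)c2)cc1 | intermediate
18 | 1-[(1S,2R)-2-[2-(dimethoxymethyl)-4,6-dimethoxyphenyl]-1-(methoxymethoxy)-2-(4-methoxyphenyl)ethyl]-3,5-bis(triisopropylsilyloxy)benzene | COc1ccc([C@H](c2c(OC)cc(OC)cc2C(OC)OC)[C@H](OCOC)c2cc(O[Si](C(C)C)(C(C)C)C(C)C)cc(O[Si](C(C)C)(C(C)C)C(C)C)c2)cc1 | intermediate
19 | 2-[(1R,2S)-2-[3,5-bis(triisopropylsilyloxy)phenyl]-2-(methoxymethoxy)-1-(4-methoxyphenyl)ethyl]-3,5-dimethoxybenzaldehyde | COc1ccc([C@H](c2c(OC)cc(OC)cc2C=O)[C@H](OCOC)c2cc(O[Si](C(C)C)(C(C)C)C(C)C)cc(O[Si](C(C)C)(C(C)C)C(C)C)c2)cc1 | intermediate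
20 | 2-[(E)-2-{2-[(1R,2S)-2-[3,5-bis(triisopropylsilyloxy)phenyl]-2-(methoxymethoxy)-1-(4-methoxyphenyl)ethyl]-3,5-dimethoxyphenyl}ethenyl]-4,4,5,5-tetramethyl-1,3,2-dioxaborolane | COc1ccc([C@H](c2c(OC)cc(OC)cc2/C=C/B2OC(C)(C)C(C)(C)O2)[C@H](OCOC)c2cc(O[Si](C(C)C)(C(C)C)C(C)C)cc(O[Si](C(C)C)(C(C)C)C(C)C)c2)cc1 | intermediate
21 | 2,6-dihydroxy-4-methoxybenzaldehyde | COc1cc(O)c(C=O)c(O)c1 | starting material
22 | 4-methoxy-2,6-bis(methoxymethoxy)benzaldehyde | COCOc1cc(OC)cc(OCOC)c1C=O | intermediate
23 | 2-ethynyl-5-methoxy-1,3-bis(methoxymethoxy)benzene | COCOc1cc(OC)cc(OCOC)c1C#C | intermediate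
24 | 2-{(E)-2-[4-methoxy-2,6-bis(methoxymethoxy)phenyl]ethenyl}-1,3,2-benzodioxaborole | COCOc1cc(OC)cc(OCOC)c1/C=C/B1Oc2ccccc2O1 | intermediate
25 | (E)-2-[4-methoxy-2,6-bis(methoxymethoxy)phenyl]ethenylboronic acid mac ester | COCOc1cc(OC)cc(OCOC)c1/C=C/B1O[C@]2(C)c3cccc4cccc(c34)[C@]2(C)O1 | intermediate
26 | 3,5-dimethoxyphenol | COc1cc(O)cc(OC)c1 | starting material
27 | 3,5-dimethoxyphenyl trifluoromethanesulfonate | COc1cc(OC)cc(OS(=O)(=O)C(F)(F)F)c1 | intermediate
28 | 1-bromo-4-methoxybenzene | COc1ccc(Br)cc1 | starting material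
29 | 4-methoxyphenyllithium (titrated ethereal solution) | [Li]c1ccc(OC)cc1 | intermediate
30 | lithium borate (ate) complex from 25 and 29 | [Li+].COCOc1cc(OC)cc(OCOC)c1/C=C/[B-]1(c2ccc(OC)cc2)O[C@]2(C)c3cccc4cccc(c34)[C@]2(C)O1 | intermediate
31 | (1S,2R)-2-(3,5-dimethoxyphenyl)-2-[4-methoxy-2,6-bis(methoxymethoxy)phenyl]-1-(4-methoxyphenyl)ethylboronic acid mac ester | COc1cc(OC)cc([C@H](c2c(OCOC)cc(OC)cc2OCOC)[C@H](B2O[C@]3(C)c4cccc5cccc(c45)[C@]3(C)O2)c2ccc(OC)cc2)c1 | intermediate
32 | (1S,2R)-2-(3,5-dimethoxyphenyl)-2-[4-methoxy-2,6-bis(methoxymethoxy)phenyl]-1-(4-methoxyphenyl)ethan-1-ol | COc1cc(OC)cc([C@H](c2c(OCOC)cc(OC)cc2OCOC)[C@H](O)c2ccc(OC)cc2)c1 | intermediate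
33 | (2R,3R)-3-(3,5-dimethoxyphenyl)-6-methoxy-2-(4-methoxyphenyl)-2,3-dihydro-1-benzofuran-4-ol | Oc1cc(OC)cc2c1[C@@H](c1cc(OC)cc(OC)c1)[C@H](c1ccc(OC)cc1)O2 | intermediate
34 | (2R,3R)-3-(3,5-dimethoxyphenyl)-6-methoxy-2-(4-methoxyphenyl)-2,3-dihydro-1-benzofuran-4-yl trifluoromethanesulfonate | O=S(=O)(Oc1cc(OC)cc2c1[C@@H](c1cc(OC)cc(OC)c1)[C@H](c1ccc(OC)cc1)O2)C(F)(F)F | intermediate
35 | 5-chloro-2-hydroxybenzaldehyde | Oc1ccc(Cl)cc1C=O | starting material
36 | 5-chloro-2-(methoxymethoxy)benzaldehyde | COCOc1ccc(Cl)cc1C=O | intermediate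
37 | 4-chloro-2-ethynyl-1-(methoxymethoxy)benzene | COCOc1ccc(Cl)cc1C#C | intermediate
38 | 2-{(E)-2-[5-chloro-2-(methoxymethoxy)phenyl]ethenyl}-1,3,2-benzodioxaborole | COCOc1ccc(Cl)cc1/C=C/B1Oc2ccccc2O1 | intermediate
39 | (E)-2-[5-chloro-2-(methoxymethoxy)phenyl]ethenylboronic acid mac ester | COCOc1ccc(Cl)cc1/C=C/B1O[C@]2(C)c3cccc4cccc(c34)[C@]2(C)O1 | intermediate
40 | lithium borate (ate) complex from 39 and 29 | [Li+].COCOc1ccc(Cl)cc1/C=C/[B-]1(c2ccc(OC)cc2)O[C@]2(C)c3cccc4cccc(c34)[C@]2(C)O1 | intermediate
41 | (1S,2R)-2-[5-chloro-2-(methoxymethoxy)phenyl]-2-[(2R,3R)-3-(3,5-dimethoxyphenyl)-6-methoxy-2-(4-methoxyphenyl)-2,3-dihydro-1-benzofuran-4-yl]-1-(4-methoxyphenyl)ethylboronic acid mac ester | COc1cc([C@H](c2cc(Cl)ccc2OCOC)[C@H](B2O[C@]3(C)c4cccc5cccc(c45)[C@]3(C)O2)c2ccc(OC)cc2)c2c(c1)O[C@@H](c1ccc(OC)cc1)[C@@H]2c1cc(OC)cc(OC)c1 | intermediate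
42 | (1S,2R)-2-[5-chloro-2-(methoxymethoxy)phenyl]-2-[(2R,3R)-3-(3,5-dimethoxyphenyl)-6-methoxy-2-(4-methoxyphenyl)-2,3-dihydro-1-benzofuran-4-yl]-1-(4-methoxyphenyl)ethan-1-ol | COc1cc([C@H](c2cc(Cl)ccc2OCOC)[C@H](O)c2ccc(OC)cc2)c2c(c1)O[C@@H](c1ccc(OC)cc1)[C@@H]2c1cc(OC)cc(OC)c1 | intermediate
43 | (2R,3R)-5-chloro-3-[(2R,3R)-3-(3,5-dimethoxyphenyl)-6-methoxy-2-(4-methoxyphenyl)-2,3-dihydro-1-benzofuran-4-yl]-2-(4-methoxyphenyl)-2,3-dihydro-1-benzofuran | Clc1ccc2c(c1)[C@@H](c1cc(OC)cc3c1[C@@H](c1cc(OC)cc(OC)c1)[C@H](c1ccc(OC)cc1)O3)[C@H](c1ccc(OC)cc1)O2 | intermediate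
44 | E-stilbene from 20 and 43: bis(triisopropylsilyl) ether of 45 | COc1ccc([C@H](c2c(OC)cc(OC)cc2/C=C/c2ccc3c(c2)[C@@H](c2cc(OC)cc4c2[C@@H](c2cc(OC)cc(OC)c2)[C@H](c2ccc(OC)cc2)O4)[C@H](c2ccc(OC)cc2)O3)[C@H](OCOC)c2cc(O[Si](C(C)C)(C(C)C)C(C)C)cc(O[Si](C(C)C)(C(C)C)C(C)C)c2)cc1 | intermediate
45 | 5-[(1S,2R)-2-{2-[(E)-2-(ring B/C unit of 43, bonded at C5 of ring B)ethenyl]-4,6-dimethoxyphenyl}-1-(methoxymethoxy)-2-(4-methoxyphenyl)ethyl]benzene-1,3-diol | COc1ccc([C@H](c2c(OC)cc(OC)cc2/C=C/c2ccc3c(c2)[C@@H](c2cc(OC)cc4c2[C@@H](c2cc(OC)cc(OC)c2)[C@H](c2ccc(OC)cc2)O4)[C@H](c2ccc(OC)cc2)O3)[C@H](OCOC)c2cc(O)cc(O)c2)cc1 | intermediate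
46 | Cb-O-methoxymethyl octa-O-methyl ether of 47, arene E phenol free (Ca R, Cb S, C3A R, C2A R, C3B R, C2B R, C3C R, C2C R) | COc1ccc([C@@H]2c3c(OC)cc(OC)cc3[C@@H]3c4c(cc(O)cc4[C@H]2OCOC)O[C@H]3c2ccc3c(c2)[C@@H](c2cc(OC)cc4c2[C@@H](c2cc(OC)cc(OC)c2)[C@H](c2ccc(OC)cc2)O4)[C@H](c2ccc(OC)cc2)O3)cc1 | intermediate
47 | CNP0132116.1 (Ca R, Cb S, C3A R, C2A R, C3B R, C2B R, C3C R, C2C R) | Oc1ccc([C@@H]2c3c(O)cc(O)cc3[C@@H]3c4c(cc(O)cc4[C@H]2O)O[C@H]3c2ccc3c(c2)[C@@H](c2cc(O)cc4c2[C@@H](c2cc(O)cc(O)c2)[C@H](c2ccc(O)cc2)O4)[C@H](c2ccc(O)cc2)O3)cc1 | target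

## Step count and least certain steps

Total: 28 steps. Longest linear sequence: 12 steps (from 3: steps 2, 3, 4, 5, 8, 9, 10, 11, 12, 26, 27, 28).

**Step 27 (proposed new method).** The most likely failure is poor facial selectivity in the C–C bond formation at C3A, because nothing but the conformation of the Ca–Cb tether decides which face of the alkene meets the arene. The next most likely failures are further oxidation of the product phenol or of another electron-rich ring by the persulfate-derived oxidant, and capture of the C2A cation by an outside nucleophile before the phenol oxygen closes.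

The fallback uses polar, known reactions; it sets out from 19 and 43 and comes back at 46. TBAF frees the resorcinol of 19, and the phenoxide adds through its ortho carbon to the aldehyde (phenoxide hydroxyalkylation) to give the dibenzosuberol F1. In parallel, 43 is hydroxymethylated by palladium-catalysed coupling with potassium acetoxymethyltrifluoroborate (Pd(OAc)2, dicyclohexylphosphino-biaryl ligand, Na2CO3, dioxane/H2O) to the benzylic alcohol F3, which with tetrahydrothiophene and HBF4 gives the sulfonium tetrafluoroborate F4. F1 and F4 are then combined with Cs2CO3 in CH2Cl2: F1 loses water to the ortho-quinone methide F2, the sulfur ylide from F4 adds to its exocyclic carbon, and the phenoxide displaces tetrahydrothiophene. This (4+1) annulation, a known route to trans-2,3-disubstituted dihydrobenzofurans, gives 46. The facial selectivity is still substrate-controlled, but no oxidant is present.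

**Step 8 (key step).** The most likely failure is direct transfer of the alkenyl group from boron to palladium (Suzuki–Miyaura pathway) instead of the 1,2-shift, because the β-aryl group with two ortho substituents hinders alkene binding. The same hindrance may lower the enantioselectivity, and residual bromide may stall the catalyst. What is learned here transfers to steps 18 and 24.

The fallback builds the same alcohol by epoxide opening; it sets out from 11 and 4 and comes back at 17. Heck coupling of 11 with 4-methoxystyrene (Pd(OAc)2, P(o-tol)3, Et3N, DMF) gives the E-stilbene F5, and Shi epoxidation (D-fructose-derived ketone, Oxone 2KHSO5·KHSO4·K2SO4, K2CO3 buffer) gives the (R,R)-epoxide F6. Separately, 4 is acetalised (HC(OMe)3, TsOH, MeOH) to the bromo acetal F7, and bromine–lithium exchange (t-BuLi, −78 °C) gives the aryllithium F8. F8 with BF3·OEt2 opens F6 at the carbon bearing the 4-methoxyphenyl group with inversion. Syn epoxidation of the E-alkene followed by anti opening gives the same relative configuration as anti addition in step 8, so the product is 17.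

**Step 28.** The most likely failure is ionisation of benzylic C–O bonds under the Lewis acid: opening of ring B at C2B followed by Friedel–Crafts capture of the cation by the neighbouring resorcinol ring, or aryl-assisted loss of the oxygen at Cb.

The fallback avoids cations; it sets out from 46 and comes back at 47. Dilute HCl in MeOH at rt removes the MOM group and gives the octamethyl ether carbinol F9. F9 is then demethylated with MeMgI without solvent at about 160 °C, where the methyl groups are removed by nucleophilic attack at carbon and the benzylic C–O bonds are not activated; acidic work-up gives 47.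

## Further compounds

F1 | step 27 | dibenzosuberol from closure of the resorcinol of 19 onto its aldehyde (Ca R, Cb S, carbinol carbon as a mixture) | COc1ccc([C@@H]2c3c(OC)cc(OC)cc3C(O)c3c(O)cc(O)cc3[C@H]2OCOC)cc1
F2 | step 27 | ortho-quinone methide formed from F1 by loss of water | COc1ccc([C@@H]2c3c(OC)cc(OC)cc3C=C3C(=O)C=C(O)C=C3[C@H]2OCOC)cc1
F3 | step 27 | {(2R,3R)-3-[(2R,3R)-3-(3,5-dimethoxyphenyl)-6-methoxy-2-(4-methoxyphenyl)-2,3-dihydro-1-benzofuran-4-yl]-2-(4-methoxyphenyl)-2,3-dihydro-1-benzofuran-5-yl}methanol | OCc1ccc2c(c1)[C@@H](c1cc(OC)cc3c1[C@@H](c1cc(OC)cc(OC)c1)[C@H](c1ccc(OC)cc1)O3)[C@H](c1ccc(OC)cc1)O2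
F4 | step 27 | 1-({(2R,3R)-3-[(2R,3R)-3-(3,5-dimethoxyphenyl)-6-methoxy-2-(4-methoxyphenyl)-2,3-dihydro-1-benzofuran-4-yl]-2-(4-methoxyphenyl)-2,3-dihydro-1-benzofuran-5-yl}methyl)tetrahydrothiophenium tetrafluoroborate | F[B-](F)(F)F.C1CC[S+](C1)Cc1ccc2c(c1)[C@@H](c1cc(OC)cc3c1[C@@H](c1cc(OC)cc(OC)c1)[C@H](c1ccc(OC)cc1)O3)[C@H](c1ccc(OC)cc1)O2
F5 | step 8 | (E)-1-[3,5-bis(triisopropylsilyloxy)phenyl]-2-(4-methoxyphenyl)ethene | COc1ccc(/C=C/c2cc(O[Si](C(C)C)(C(C)C)C(C)C)cc(O[Si](C(C)C)(C(C)C)C(C)C)c2)cc1
F6 | step 8 | (2R,3R)-2-[3,5-bis(triisopropylsilyloxy)phenyl]-3-(4-methoxyphenyl)oxirane | COc1ccc([C@H]2O[C@@H]2c2cc(O[Si](C(C)C)(C(C)C)C(C)C)cc(O[Si](C(C)C)(C(C)C)C(C)C)c2)cc1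
F7 | step 8 | 2-bromo-1-(dimethoxymethyl)-3,5-dimethoxybenzene | COc1cc(OC)c(Br)c(C(OC)OC)c1
F8 | step 8 | 2-(dimethoxymethyl)-4,6-dimethoxyphenyllithium | [Li]c1c(OC)cc(OC)cc1C(OC)OC
F9 | step 28 | octa-O-methyl ether of 47 with free Cb hydroxyl and free arene E phenol | COc1ccc([C@@H]2c3c(OC)cc(OC)cc3[C@@H]3c4c(cc(O)cc4[C@H]2O)O[C@H]3c2ccc3c(c2)[C@@H](c2cc(OC)cc4c2[C@@H](c2cc(OC)cc(OC)c2)[C@H](c2ccc(OC)cc2)O4)[C@H](c2ccc(OC)cc2)O3)cc1
A1 | alternative 1 | (2R,3R)-5-bromo-3-{2-(3,5-dimethoxybenzyl)-3-hydroxy-5-[(triisopropylsilyl)oxy]phenyl}-2-(4-methoxyphenyl)-2,3-dihydro-1-benzofuran | Brc1ccc2c(c1)[C@@H](c1cc(O[Si](C(C)C)(C(C)C)C(C)C)cc(O)c1Cc1cc(OC)cc(OC)c1)[C@H](c1ccc(OC)cc1)O2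
A2 | alternative 1 | 3-[(2R,3R)-5-bromo-2-(4-methoxyphenyl)-2,3-dihydro-1-benzofuran-3-yl]-4-(3,5-dimethoxybenzyl)cyclobut-2-en-1-one | Brc1ccc2c(c1)[C@@H](C1=CC(=O)C1Cc1cc(OC)cc(OC)c1)[C@H](c1ccc(OC)cc1)O2
A3 | alternative 1 | (ethynyloxy)triisopropylsilane | C#CO[Si](C(C)C)(C(C)C)C(C)C
A4 | alternative 2 | octa-O-methyl cycloheptanone with free 4-hydroxyphenyl group | Oc1ccc([C@@H]2c3c(OC)cc(OC)cc3[C@@H]3c4c(cc(OC)cc4C2=O)O[C@H]3c2ccc3c(c2)[C@@H](c2cc(OC)cc4c2[C@@H](c2cc(OC)cc(OC)c2)[C@H](c2ccc(OC)cc2)O4)[C@H](c2ccc(OC)cc2)O3)cc1
A5 | alternative 2 | ring A aldehyde carrying the para-quinone methide on arene D | O=C1C=CC(=Cc2c(OC)cc(OC)cc2[C@@H]2c3c(cc(OC)cc3C=O)O[C@H]2c2ccc3c(c2)[C@@H](c2cc(OC)cc4c2[C@@H](c2cc(OC)cc(OC)c2)[C@H](c2ccc(OC)cc2)O4)[C@H](c2ccc(OC)cc2)O3)C=C1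
A6 | alternative 3 | (2R,3R)-5-bromo-3-[(2R,3R)-3-(3,5-dimethoxyphenyl)-6-methoxy-2-(4-methoxyphenyl)-2,3-dihydro-1-benzofuran-4-yl]-2-(4-methoxyphenyl)-2,3-dihydro-1-benzofuran | Brc1ccc2c(c1)[C@@H](c1cc(OC)cc3c1[C@@H](c1cc(OC)cc(OC)c1)[C@H](c1ccc(OC)cc1)O3)[C@H](c1ccc(OC)cc1)O2
A7 | alternative 3 | diol diphenol (both carbinol centres as mixtures) | Oc1ccc(Br)cc1[C@@H](c1cc(OC)cc(O)c1[C@@H](c1cc(OC)cc(OC)c1)C(O)c1ccc(OC)cc1)C(O)c1ccc(OC)cc1
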